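The readings are simulated with constants of no real substance.

Leave the flask closed and stirred, and do not quench it yet. Add nothing; the reckoning below holds for this charge.

- south: starting material 0.050 M; protic impurity 0.010 M; the very flask that is asked about, followed so far
- flask: starting material 0.050 M; protic impurity 0.0100 M; time 5.0 min

- south (time / s: isomer of the product A / %, target / %): 15.0: 1.0, 5.5; 30.0: 2.4, 9.5; 50.0: 7.0, 13.1; 60.0: 8.7, 14.5; 80.0: 14.1, 15.7; 90.0: 16.6, 16.6

(each reading ± 0.3 percentage points)

- ratio of isomer of the product A to target at 6.0 s
- ratio of isomer of the product A to target at 40 s
- ratio of isomer of the product A to target at 5.0 min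

At 90.0 s the flask reads 16.6 % target and 16.6 % isomer of the product A, level with each other. Work with the fraction left, meaning whatever is not yet target or isomer. Take minus its logarithm over the time. The last reading gives 0.269 /min for this clearing constant, an apparent first-order constant. The first reading gives 0.269 /min, so the fraction left has fallen exponentially so far.

Expect 26.1 % left in the flask at 5.0 min, with 73.9 % in target and isomer together. The ratio is that sum over target, minus one. Hold target at its last reading and my ratio is 3.45. Any fall in target raises it.

The forecast gives 0.12, 0.39 and 2.8, and it “assumes the first-order behaviour continues and target stays stable”. My figure stands above its last one.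

The flask gives 0.0538, 0.391 and 5.08.

    other conformer + protic impurity → quenched substrate (k = 0.420 /M/s)
    starting material → target (k = 0.00430 /s)
    target ⇌ isomer of the product A (K = 14.0, k = 0.00660 /s)
    target ⇌ isomer of the product B (K = 0.260, k = 0.00190 /s)
    starting material ⇌ other conformer (K = 19.0, k = 0.00690 /s)
    other conformer → isomer of the product A (k = 0.00690 /s)

At 5.00 min the flask holds 58.2 % isomer and 11.5 % target, so 30.3 % is left against the reckoned 26.1 %. Target has dropped below its highest amount, 17.0 %. Part of the high ratio comes from target turning into isomer: with that step removed, both ways, the ratio is 1.13 instead of 5.08. Part of the ratio at 6.0 s comes from starting material turning into other conformer: with that step removed, both ways, it is 0.0200 instead of 0.0538. The neighbour charged with 0.013 M starting material holds 11.4 % target and 55.9 % isomer at 5.00 min, which leaves 32.7 %, a clearing constant of 0.224 /min.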